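No flask can turn more first nucleophile into target than the protic impurity leaves it, so for the quick number you asked for I began at the far end. If the impurity takes its whole charge one for one, the target ceiling is (c(first nucleophile) − c(protic impurity))/c(substrate), which came to 50.0 % of the substrate for your charges. That made first nucleophile the limiting reagent for target, with 0.0500 M against 0.10 M. Noon had a ceiling of 25.0 %, and its target read 20.4 % at 40.0 min and 22.5 % at 80.0 min, while its other capture product reached 32.8 %.

| flask | substrate | first nucleophile | protic impurity | solid second nucleophile | temperature | remark | time |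
|---|---|---|---|---|---|---|---|
| dusk | 0.10 M | 0.050 M (in portions, 3) | 0.050 M | 0.18 M | −2 °C | run made earlier; portions every 80 s |  |
| noon | 0.10 M | 0.075 M (in portions, 3) | 0.050 M | 0.18 M | 14 °C | run made earlier; portions every 80 s |  |
| summer | 0.050 M | 0.10 M (in portions, 3) | 0.050 M | 0.18 M | −2 °C | run made earlier; portions every 80 s |  |
| south | 0.10 M | 0.100 M (in portions, 3) | 0.0500 M | 0.180 M | 5 °C | the portions of first nucleophile follow each other after 80 s, the first at the start | 1.5 h |
| east | 0.10 M | 0.100 M (in portions, 3) | 0.0500 M | 0.180 M | 20 °C | the portions of first nucleophile follow each other after 80 s, the first at the start | 1.5 h |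
| north-west | 0.10 M | 0.100 M (in portions, 3) | 0.0500 M | 0.180 M | −10 °C | the portions of first nucleophile follow each other after 80 s, the first at the start | 1.5 h |

- dusk (time / min: target / %, other capture product / %, substrate / %): 8.00: 1.4, 0, 99.5; 20.0: 1.8, 0, 98.4; 40.0: 0.2, 1.9, 97.6; 60.0: 3.1, 5.2, 94.7; 80.0: 2.6, 9.1, 92.4; 120: 6.0, 6.8, 88.9
- noon (time / min: target / %, other capture product / %, substrate / %): 5.00: 3.5, 0.8, 95.6; 10.0: 9.0, 1.5, 89.6; 15.0: 11.3, 3.9, 86.5; 25.0: 17.4, 6.4, 75.5; 40.0: 20.4, 14.8, 66.4; 80.0: 22.5, 32.8, 42.2
- summer (time / min: target / %, other capture product / %, substrate / %): 10.0: 0.6, 0, 99.1; 25.0: 1.7, 0.8, 97.6; 50.0: 3.8, 0.9, 94.7; 80.0: 6.4, 4.2, 91.9; 120: 8.6, 6.4, 87.1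

(readings scatter by 1 percentage point)

- at the start none of the solid second nucleophile is in solution

- which flask leads in share of target in all that became target or other capture product ("all alike" within 1.5 percentage points) (south / east / north-west / all alike)
- share of target in all that became target or other capture product, south
- share of target in all that became target or other capture product, east
- share of target in all that became target or other capture product, north-west

At the near end the solid second nucleophile started undissolved, so I expected the first captures to give target. At the far end, a fully converted flask in which the impurity had taken its whole charge could hold a share of target no higher than the ceiling. Joining the two ends, I expected the share to sink towards 50.0 % as conversion went on, which put east near that figure and not in the lead.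

The forecast gave 65 % for south, 51 % for east and 68 % for north-west, with north-west ahead. Its ground for east was: “East suffers from depleted nucleophile”.

The flasks gave 54.4 % for south, 51.0 % for east and 60.8 % for north-west, so north-west led. The forecast stood 11 percentage points high on south.

    substrate → intermediate (k = 3.92 × 10⁻⁴ s⁻¹, Ea = 93.0 kJ mol⁻¹)
    first nucleophile + intermediate → target (k = 1.35 L mol⁻¹ s⁻¹, Ea = 51.0 kJ mol⁻¹)
    second nucleophile + intermediate → other capture product (k = 2.20 L mol⁻¹ s⁻¹, Ea = 54.0 kJ mol⁻¹)
    first nucleophile + protic impurity → quenched reagent (k = 0.0414 L mol⁻¹ s⁻¹, Ea = 49.0 kJ mol⁻¹)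
    solid second nucleophile ⇌ second nucleophile, rate k5*(cs5 - [second nucleophile]) while solid is left; crystals form when [second nucleophile] > cs5 (solubility = 0.0850 M, k = 2.17 × 10⁻⁴ s⁻¹)
    (constants at 20 °C)

None of the shares had stopped moving. Left until 15.0 h, east changed least: its share went to 45.6 %, its substrate to 0 %, and its target from 44.8 % to 45.6 %, below the ceiling. East then led, ahead of south at 29.6 % and north-west at 32.4 %, with 76.1 % of the substrate still standing in north-west. The repeat of south at 30 °C went above the ceiling by 1.50 h: target stood at 58.7 %, with first nucleophile at 0 % and 17.4 % of the protic impurity unquenched.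

The data are calculated on assumed constants, and the scatter is random.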